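Everything rests on cutting, at each benzylic quaternary carbon (the sp3 carbon on C1 of ring A, R, and on C1 of ring B, S), the bond to its methyl carbon: methyl and vinyl there map onto the CH2O and CHO carbons of a 3-aryl-2,3-epoxy alcohol. One aluminium-promoted semipinacol step moves both siloxymethyl groups onto the tertiary benzylic epoxide carbons, so both C(quaternary)–CH2O bonds, both stereocentres and two aldehydes arise together. The precursor is a diaryl ether bis(epoxy silyl ether), made by a twofold Sharpless epoxidation of an E allylic alcohol on ring A and a Z allylic alcohol on ring B, with the ring B catechol masked as bis(methoxymethyl) ether.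

Key step: step 13

Assumption: (3-hydroxy-4-methoxyphenyl)boronic acid 6 and 3-bromocatechol 10 are taken as commercial.

Design remarks:
- Both alkene geometries come from one β-keto ester through its E and Z enol triflates and stereoretentive Suzuki coupling. Carbomagnesiation of an arylpropargyl alcohol is not used for the E arm, because it would place the chain on C2 instead of C3.
- The ring B catechol is carried as a bis(methoxymethyl) ether, because a vicinal dimethoxy unit could only be unmasked under forcing conditions. Ring A keeps the single methyl ether of the commercial boronic acid, which thiolate should cleave on its own.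
- The diaryl ether is formed at the allylic alcohol level, where base cannot scramble the alkene geometry.
- Stereochemical bookkeeping: L-(+)-tartrate epoxidises both arms on the same face relative to CH2OH, giving (2S,3S) on the E arm and (2S,3R) on the Z arm. The anti shift should then give S on ring A and R on ring B at the aldehyde stage. These descriptors read R and S once CHO has become vinyl and CH2O has become methyl, with no spatial change.

Step 1
Reactants: 1 methyl acetoacetate; 2 geranyl chloride
Product: 4 methyl (6E)-7,11-dimethyl-3-oxododeca-6,10-dienoate, via methyl acetoacetate dianion 3 (not isolated)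
Conditions: NaH, THF, 0 °C; n-BuLi, 0 °C; then 2, 0 °C → rt
Reagents that add atoms: none
Why: Acetoacetate dianion γ-alkylation, in which the more basic terminal carbanion should displace the primary allylic chloride by SN2 without allylic transposition, so the E alkene of the geranyl unit is kept.

Step 2
Reactants: 4 methyl (6E)-7,11-dimethyl-3-oxododeca-6,10-dienoate
Product: 5 methyl (2E,6E)-7,11-dimethyl-3-[(trifluoromethylsulfonyl)oxy]dodeca-2,6,10-trienoate
Conditions: Tf2O, aq. Me4NOH, hexanes, 5–10 °C
Reagents that add atoms: trifluoromethanesulfonic anhydride, O=S(=O)(OS(=O)(=O)C(F)(F)F)C(F)(F)F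
Why: Stereoselective enol triflation of a β-keto ester, in which the non-chelated ammonium enolate should adopt the dipole-minimised geometry and be trapped on oxygen with the triflate trans to the ester.

Step 3
Reactants: 5 methyl (2E,6E)-7,11-dimethyl-3-[(trifluoromethylsulfonyl)oxy]dodeca-2,6,10-trienoate; 6 (3-hydroxy-4-methoxyphenyl)boronic acid
Product: 7 methyl (2E,6E)-3-(3-hydroxy-4-methoxyphenyl)-7,11-dimethyldodeca-2,6,10-trienoate
Conditions: Pd(PPh3)4 (cat.), K2CO3, THF/H2O, 40 °C
Reagents that add atoms: none
Why: Suzuki–Miyaura coupling of an activated enol triflate, which should proceed with retention of alkene geometry and so place the aryl ring trans to the ester (E arm), the free phenol being tolerated as its phenoxide.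

Step 4
Reactants: 7 methyl (2E,6E)-3-(3-hydroxy-4-methoxyphenyl)-7,11-dimethyldodeca-2,6,10-trienoate
Product: 8 (2E,6E)-3-(3-hydroxy-4-methoxyphenyl)-7,11-dimethyldodeca-2,6,10-trien-1-ol
Conditions: iBu2AlH (excess), CH2Cl2, −78 → 0 °C; aq. potassium sodium tartrate
Reagents that add atoms: none
Why: Aluminium hydride 1,2-reduction of an enoate to the allylic alcohol, which should leave the trisubstituted alkenes and their geometry untouched, one extra equivalent being consumed by the phenol.

Step 5
Reactants: 4 methyl (6E)-7,11-dimethyl-3-oxododeca-6,10-dienoate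
Product: 9 methyl (2Z,6E)-7,11-dimethyl-3-[(trifluoromethylsulfonyl)oxy]dodeca-2,6,10-trienoate
Conditions: Tf2O, sat. aq. LiOH, toluene, 5–10 °C
Reagents that add atoms: trifluoromethanesulfonic anhydride, O=S(=O)(OS(=O)(=O)C(F)(F)F)C(F)(F)F
Why: Stereoselective enol triflation of a β-keto ester, in which the lithium-chelated enolate should hold the enolate oxygen cis to the ester and deliver the Z enol triflate.

Step 6
Reactants: 10 3-bromobenzene-1,2-diol
Product: 11 1-bromo-2,3-bis(methoxymethoxy)benzene
Conditions: MOMCl, iPr2NEt, CH2Cl2, 0 °C → rt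
Reagents that add atoms: chloromethyl methyl ether, COCCl
Why: O-alkylation of both phenols with an α-chloro ether (acetal protection), which should give a catechol mask that is stable to base and hydride and is removed later by mild acid.

Step 7
Reactants: 11 1-bromo-2,3-bis(methoxymethoxy)benzene
Product: 12 2-[3-bromo-4,5-bis(methoxymethoxy)phenyl]-4,4,5,5-tetramethyl-1,3,2-dioxaborolane
Conditions: [Ir(OMe)(1,5-cyclooctadiene)]2 (cat.), 4,4′-di-tert-butyl-2,2′-bipyridine, B2pin2, THF, 70 °C
Reagents that add atoms: bis(pinacolato)diboron, CC1(C)OB(OC1(C)C)B1OC(C)(C)C(C)(C)O1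
Why: Iridium-catalysed aromatic C–H borylation is governed by sterics, so only the C5–H bond, the single one without an ortho substituent, should react while the aryl bromide is tolerated.

Step 8
Reactants: 9 methyl (2Z,6E)-7,11-dimethyl-3-[(trifluoromethylsulfonyl)oxy]dodeca-2,6,10-trienoate; 12 2-[3-bromo-4,5-bis(methoxymethoxy)phenyl]-4,4,5,5-tetramethyl-1,3,2-dioxaborolane
Product: 13 methyl (2Z,6E)-3-[3-bromo-4,5-bis(methoxymethoxy)phenyl]-7,11-dimethyldodeca-2,6,10-trienoate
Conditions: Pd(PPh3)4 (cat.), aq. K3PO4, THF, rt → 40 °C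
Reagents that add atoms: none
Why: Suzuki–Miyaura coupling with retention, in which zerovalent palladium should insert into the activated enol triflate far faster than into the electron-rich ortho-alkoxy aryl bromide, placing the aryl ring cis to the ester (Z arm).

Step 9
Reactants: 13 methyl (2Z,6E)-3-[3-bromo-4,5-bis(methoxymethoxy)phenyl]-7,11-dimethyldodeca-2,6,10-trienoate
Product: 14 (2Z,6E)-3-[3-bromo-4,5-bis(methoxymethoxy)phenyl]-7,11-dimethyldodeca-2,6,10-trien-1-ol
Conditions: iBu2AlH, CH2Cl2, −78 °C; aq. potassium sodium tartrate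
Reagents that add atoms: none
Why: Aluminium hydride 1,2-reduction of the enoate at low temperature, which should spare the aryl bromide, the acetals and the Z geometry.

Step 10
Reactants: 8 (2E,6E)-3-(3-hydroxy-4-methoxyphenyl)-7,11-dimethyldodeca-2,6,10-trien-1-ol; 14 (2Z,6E)-3-[3-bromo-4,5-bis(methoxymethoxy)phenyl]-7,11-dimethyldodeca-2,6,10-trien-1-ol
Product: 15 (2E,6E)-3-[3-[5-[(2Z,6E)-1-hydroxy-7,11-dimethyldodeca-2,6,10-trien-3-yl]-2,3-bis(methoxymethoxy)phenoxy]-4-methoxyphenyl]-7,11-dimethyldodeca-2,6,10-trien-1-ol
Conditions: CuI (cat.), picolinic acid, K3PO4, DMSO, 85 °C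
Reagents that add atoms: none
Why: Ullmann-type copper-catalysed diaryl ether coupling with a picolinate ligand, which tolerates ortho substituents on both partners and should arylate only the phosphate-deprotonated phenol, not the two primary allylic alcohols.

Step 11
Reactants: 15 (2E,6E)-3-[3-[5-[(2Z,6E)-1-hydroxy-7,11-dimethyldodeca-2,6,10-trien-3-yl]-2,3-bis(methoxymethoxy)phenoxy]-4-methoxyphenyl]-7,11-dimethyldodeca-2,6,10-trien-1-ol
Product: 16 bis(epoxy alcohol) of 15 with (2S,3S) oxirane on the ring A arm and (2S,3R) oxirane on the ring B arm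
Conditions: Ti(OiPr)4 (cat.), L-(+)-diisopropyl tartrate, tBuOOH, 4 Å MS, CH2Cl2, −25 °C
Reagents that add atoms: tert-butyl hydroperoxide, CC(C)(C)OO
Why: Twofold Sharpless asymmetric epoxidation, in which the titanium tartrate should deliver oxygen to the same face of both allylic alcohols relative to CH2OH (2S at both C2, hence 3S from the E arm and 3R from the Z arm) and leave the four remote alkenes alone, the catalytic sieve protocol limiting opening of the benzylic epoxides.

Step 12
Reactants: 16 bis(epoxy alcohol) of 15 with (2S,3S) oxirane on the ring A arm and (2S,3R) oxirane on the ring B arm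
Product: 17 bis(tert-butyldimethylsilyl ether) of 16
Conditions: TBSCl, imidazole, DMF, 0 °C → rt
Reagents that add atoms: tert-butyldimethylsilyl chloride, CC(C)(C)[Si](C)(C)Cl
Why: Imidazole-buffered silylation of the two primary alcohols, a non-acidic protection that should leave the acid-labile tertiary benzylic epoxides intact.

Step 13
Reactants: 17 bis(tert-butyldimethylsilyl ether) of 16
Product: 18 bis(aldehyde) in which ring A carries the (2S,5E)-2-[(tert-butyldimethylsilyloxy)methyl]-6,10-dimethyl-1-oxoundeca-5,9-dien-2-yl group and ring B the (2R,5E) group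
Conditions: MeAl(OC6H2-4-Br-2,6-tBu2)2 (5 equiv; from Me3Al and 4-bromo-2,6-di-tert-butylphenol, CH2Cl2, rt), CH2Cl2, −78 → −40 °C
Reagents that add atoms: none
Why: The bulky oxophilic aluminium aryloxide binds each epoxide oxygen, the tertiary benzylic C3–O bond lengthens, and the siloxymethyl group on C2 migrates to C3 anti to the departing oxygen while C2 becomes the aldehyde carbon (semipinacol 1,2-shift). The closest known reaction type is the organoaluminium-promoted rearrangement of 2,3-epoxy alcohol silyl ethers to α-quaternary β-siloxy aldehydes, here run twice in one molecule. No ring is closed; two C–C bonds and two stereocentres are formed. Each quaternary centre is set by inversion at the benzylic epoxide carbon, so the (2S,3S) epoxide of the E arm should give S on ring A and the (2S,3R) epoxide of the Z arm should give R on ring B. The step needs opening at C3 only and alkyl shift ahead of hydride shift or a free cation: the aryl ring and the chain make C3 the only cation-stabilising terminus, the hindered Lewis acid at low temperature favours the anti-periplanar siloxymethyl shift, and the nearest chain alkene could only close a four-membered or a strained five-membered ring, so it should not compete.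

Step 14
Reactants: 18 bis(aldehyde) in which ring A carries the (2S,5E)-2-[(tert-butyldimethylsilyloxy)methyl]-6,10-dimethyl-1-oxoundeca-5,9-dien-2-yl group and ring B the (2R,5E) group
Product: 19 bis(vinyl) bis(silyl ether) in which ring A carries the (3S,6E)-3-[(tert-butyldimethylsilyloxy)methyl]-7,11-dimethyldodeca-1,6,10-trien-3-yl group and ring B the (3R,6E) group
Conditions: Ph3PCH3Br, KOtBu, THF, 0 °C → rt
Reagents that add atoms: methyltriphenylphosphonium bromide, C[P+](c1ccccc1)(c1ccccc1)c1ccccc1.[Br-]
Why: Twofold Wittig methylenation of aldehydes that have no α-hydrogen, so neither epimerisation nor β-elimination of the siloxy group is possible and the unstabilised ylide should reach the hindered carbonyls.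

Step 15
Reactants: 19 bis(vinyl) bis(silyl ether) in which ring A carries the (3S,6E)-3-[(tert-butyldimethylsilyloxy)methyl]-7,11-dimethyldodeca-1,6,10-trien-3-yl group and ring B the (3R,6E) group
Product: 20 diol in which ring A carries the (3S,6E)-3-(hydroxymethyl)-7,11-dimethyldodeca-1,6,10-trien-3-yl group and ring B the (3R,6E) group
Conditions: Bu4NF, THF, 0 °C → rt
Reagents that add atoms: none
Why: Fluoride-mediated desilylation of primary silyl ethers, to which the acetals, the aryl ethers and the alkenes are inert.

Step 16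
Reactants: 20 diol in which ring A carries the (3S,6E)-3-(hydroxymethyl)-7,11-dimethyldodeca-1,6,10-trien-3-yl group and ring B the (3R,6E) group
Product: 21 bis(methanesulfonate) of 20
Conditions: MsCl, Et3N, CH2Cl2, −10 °C
Reagents that add atoms: methanesulfonyl chloride, CS(=O)(=O)Cl
Why: Sulfonylation of the two neopentyl-type primary alcohols under cold basic conditions, the crude bis(mesylate) being carried on at once to avoid ionisation.

Step 17
Reactants: 21 bis(methanesulfonate) of 20
Product: 22 protected dimer in which ring A (4-methoxy) carries the (3R,6E)-3,7,11-trimethyldodeca-1,6,10-trien-3-yl group and ring B (4,5-bis(methoxymethoxy)) the (3S,6E) group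
Conditions: LiEt3BH (excess), THF, 0 → 60 °C
Reagents that add atoms: none
Why: SN2 hydride displacement of sulfonates by a trialkylborohydride, a nucleophile strong enough for neopentyl centres, which should turn each CH2OMs into methyl without touching the adjacent stereocentre (the descriptors change to R and S only through the priority rules).

Step 18
Reactants: 22 protected dimer in which ring A (4-methoxy) carries the (3R,6E)-3,7,11-trimethyldodeca-1,6,10-trien-3-yl group and ring B (4,5-bis(methoxymethoxy)) the (3S,6E) group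
Product: 23 ring A phenol of 22 with both methoxymethyl ethers on ring B retained
Conditions: NaSEt, DMF, 120 °C
Reagents that add atoms: none
Why: Thiolate SN2 demethylation of the single aryl methyl ether, conditions under which isolated alkenes are inert and the acetals should survive or be partly removed, which is harmless before the next step.

Step 19
Reactants: 23 ring A phenol of 22 with both methoxymethyl ethers on ring B retained
Product: 24 target CNP0296687.1
Conditions: 2 M HCl, MeOH/THF, 40 °C, argon
Reagents that add atoms: none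
Why: Acid-catalysed transacetalisation of aryl methoxymethyl ethers to methanol, mild enough that the trisubstituted alkenes should not be protonated, with air excluded to protect the free catechol.

Compound list
1 | methyl acetoacetate | COC(=O)CC(C)=O | starting material
2 | geranyl chloride, (2E)-1-chloro-3,7-dimethylocta-2,6-diene | CC(C)=CCC/C(C)=C/CCl | starting material
3 | methyl acetoacetate dianion (sodium lithium salt) | [Na+].[Li+].COC(=O)[CH-]C(=O)[CH2-] | intermediate
4 | methyl (6E)-7,11-dimethyl-3-oxododeca-6,10-dienoate | COC(=O)CC(=O)CC/C=C(\C)CCC=C(C)C | intermediate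
5 | methyl (2E,6E)-7,11-dimethyl-3-[(trifluoromethylsulfonyl)oxy]dodeca-2,6,10-trienoate | COC(=O)/C=C(/OS(=O)(=O)C(F)(F)F)CC/C=C(\C)CCC=C(C)C | intermediate
6 | (3-hydroxy-4-methoxyphenyl)boronic acid | COc1ccc(B(O)O)cc1O | starting material
7 | methyl (2E,6E)-3-(3-hydroxy-4-methoxyphenyl)-7,11-dimethyldodeca-2,6,10-trienoate | COC(=O)/C=C(/c1ccc(OC)c(O)c1)CC/C=C(\C)CCC=C(C)C | intermediate
8 | (2E,6E)-3-(3-hydroxy-4-methoxyphenyl)-7,11-dimethyldodeca-2,6,10-trien-1-ol | OC/C=C(/c1ccc(OC)c(O)c1)CC/C=C(\C)CCC=C(C)C | intermediate
9 | methyl (2Z,6E)-7,11-dimethyl-3-[(trifluoromethylsulfonyl)oxy]dodeca-2,6,10-trienoate | COC(=O)/C=C(\OS(=O)(=O)C(F)(F)F)CC/C=C(\C)CCC=C(C)C | intermediate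
10 | 3-bromobenzene-1,2-diol (3-bromocatechol) | Oc1cccc(Br)c1O | starting material
11 | 1-bromo-2,3-bis(methoxymethoxy)benzene | COCOc1cccc(Br)c1OCOC | intermediate
12 | 2-[3-bromo-4,5-bis(methoxymethoxy)phenyl]-4,4,5,5-tetramethyl-1,3,2-dioxaborolane | COCOc1cc(cc(Br)c1OCOC)B1OC(C)(C)C(C)(C)O1 | intermediate
13 | methyl (2Z,6E)-3-[3-bromo-4,5-bis(methoxymethoxy)phenyl]-7,11-dimethyldodeca-2,6,10-trienoate | COC(=O)/C=C(\c1cc(Br)c(OCOC)c(OCOC)c1)CC/C=C(\C)CCC=C(C)C | intermediate
14 | (2Z,6E)-3-[3-bromo-4,5-bis(methoxymethoxy)phenyl]-7,11-dimethyldodeca-2,6,10-trien-1-ol | OC/C=C(\c1cc(Br)c(OCOC)c(OCOC)c1)CC/C=C(\C)CCC=C(C)C | intermediate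
15 | (2E,6E)-3-[3-[5-[(2Z,6E)-1-hydroxy-7,11-dimethyldodeca-2,6,10-trien-3-yl]-2,3-bis(methoxymethoxy)phenoxy]-4-methoxyphenyl]-7,11-dimethyldodeca-2,6,10-trien-1-ol | OC/C=C(/c1ccc(OC)c(Oc2cc(/C(CC/C=C(\C)CCC=C(C)C)=C\CO)cc(OCOC)c2OCOC)c1)CC/C=C(\C)CCC=C(C)C | intermediate
16 | bis(epoxy alcohol) of 15: (2S,3S)-oxirane on the ring A arm, (2S,3R)-oxirane on the ring B arm; each C2 bears CH2OH, each C3 the aryl ring and the (3E)-4,8-dimethylnona-3,7-dienyl chain | OC[C@@H]1O[C@@]1(CC/C=C(\C)CCC=C(C)C)c2ccc(OC)c(Oc3cc([C@@]4(CC/C=C(\C)CCC=C(C)C)O[C@H]4CO)cc(OCOC)c3OCOC)c2 | intermediate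
17 | bis(tert-butyldimethylsilyl ether) of 16, the bis(epoxy silyl ether) precursor of the key step | CC(C)(C)[Si](C)(C)OC[C@@H]1O[C@@]1(CC/C=C(\C)CCC=C(C)C)c2ccc(OC)c(Oc3cc([C@@]4(CC/C=C(\C)CCC=C(C)C)O[C@H]4CO[Si](C)(C)C(C)(C)C)cc(OCOC)c3OCOC)c2 | intermediate
18 | bis(α-quaternary β-siloxy aldehyde): S centre on ring A, R centre on ring B, each bearing CHO, CH2OTBS, the aryl ring and the chain | CC(C)(C)[Si](C)(C)OC[C@](C=O)(CC/C=C(\C)CCC=C(C)C)c1ccc(OC)c(Oc2cc([C@@](CC/C=C(\C)CCC=C(C)C)(C=O)CO[Si](C)(C)C(C)(C)C)cc(OCOC)c2OCOC)c1 | intermediate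
19 | bis(vinyl) bis(silyl ether): (3S,6E)-3-(TBSOCH2)-7,11-dimethyldodeca-1,6,10-trien-3-yl on ring A, (3R,6E) on ring B | CC(C)(C)[Si](C)(C)OC[C@](C=C)(CC/C=C(\C)CCC=C(C)C)c1ccc(OC)c(Oc2cc([C@@](CC/C=C(\C)CCC=C(C)C)(C=C)CO[Si](C)(C)C(C)(C)C)cc(OCOC)c2OCOC)c1 | intermediate
20 | diol: (3S,6E)-3-(hydroxymethyl)-7,11-dimethyldodeca-1,6,10-trien-3-yl on ring A, (3R,6E) on ring B | OC[C@](C=C)(CC/C=C(\C)CCC=C(C)C)c1ccc(OC)c(Oc2cc([C@@](CC/C=C(\C)CCC=C(C)C)(C=C)CO)cc(OCOC)c2OCOC)c1 | intermediate
21 | bis(methanesulfonate) of 20 | CS(=O)(=O)OC[C@](C=C)(CC/C=C(\C)CCC=C(C)C)c1ccc(OC)c(Oc2cc([C@@](CC/C=C(\C)CCC=C(C)C)(C=C)COS(C)(=O)=O)cc(OCOC)c2OCOC)c1 | intermediate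
22 | protected dimer: (3R,6E)-3,7,11-trimethyldodeca-1,6,10-trien-3-yl on ring A (4-OMe), (3S,6E) on ring B (4,5-bis-OMOM) | C[C@](C=C)(CC/C=C(\C)CCC=C(C)C)c1ccc(OC)c(Oc2cc([C@@](CC/C=C(\C)CCC=C(C)C)(C=C)C)cc(OCOC)c2OCOC)c1 | intermediate
23 | ring A phenol of 22, ring B still 4,5-bis(methoxymethoxy) | C[C@](C=C)(CC/C=C(\C)CCC=C(C)C)c1ccc(O)c(Oc2cc([C@@](CC/C=C(\C)CCC=C(C)C)(C=C)C)cc(OCOC)c2OCOC)c1 | intermediate
24 | CNP0296687.1: ring A 4-hydroxy with the (3R,6E)-3,7,11-trimethyldodeca-1,6,10-trien-3-yl group at C1, linked through O at C3 to C3 of ring B, which is 4,5-dihydroxy with the (3S,6E) group at C1 | C=C[C@@](C)(CC/C=C(\C)CCC=C(C)C)c1ccc(O)c(Oc2cc([C@](C)(C=C)CC/C=C(\C)CCC=C(C)C)cc(O)c2O)c1 | target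

Total step count: 19.
Longest linear sequence: 14 steps (2 → 4 → 5 → 7 → 8 → 15 → 16 → 17 → 18 → 19 → 20 → 21 → 22 → 23 → 24).

Steps most likely to fail

Step 13. The para-alkoxy-stabilised benzylic C–O bond, above all on ring A, may ionise to a free cation before the shift. Bond rotation, hydride shift to a ketone or loss of stereospecific migration would then erode one or both quaternary centres.

Step 11. The Lewis-acidic titanium may open the electron-rich tertiary benzylic epoxy alcohols as they form, and the Z arm may be epoxidised slowly with weaker facial control. The fallback sets out from 15 and comes back at 22, bypassing the epoxides. Diol 15 is phosphorylated (ClP(O)(OEt)2, pyridine, CH2Cl2) to the bis(allylic diethyl phosphate) F1. A copper-catalysed enantioselective SN2′ methylation ((CuOTf)2·C6H6, chiral N-heterocyclic carbene or peptide-based pyridinyl imine ligand, Me2Zn, THF, −15 °C) then places methyl on both benzylic carbons with allylic transposition and gives 22 directly. One ligand enantiomer should attack the same alkene face on both arms, so the E and Z geometries again translate into R on ring A and S on ring B.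

Step 17. The neopentyl mesylates may ionise with participation of the neighbouring electron-rich aryl ring (1,2-aryl shift), or hydride may attack sulfur and return the diol. The fallback sets out from 20 and comes back at 22. Dess–Martin oxidation of 20 (CH2Cl2, NaHCO3) gives the non-enolisable bis(aldehyde) F2. Wolff–Kishner reduction under Huang-Minlon conditions (N2H4·H2O, KOH, diethylene glycol, 130 → 195 °C, argon) proceeds through the bis(hydrazone) F3 and reduces both formyl groups to methyl, giving 22 without a cationic or radical intermediate next to the stereocentres.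

Further compounds
F1 | step 11 | bis(allylic diethyl phosphate) of 15, ring A arm (2E,6E), ring B arm (2Z,6E) | CCOP(=O)(OCC)OC/C=C(/c1ccc(OC)c(Oc2cc(/C(CC/C=C(\C)CCC=C(C)C)=C\COP(=O)(OCC)OCC)cc(OCOC)c2OCOC)c1)CC/C=C(\C)CCC=C(C)C
F2 | step 17 | bis(aldehyde) from oxidation of 20: (2S,5E)-2-ethenyl-6,10-dimethyl-1-oxoundeca-5,9-dien-2-yl on ring A, (2R,5E) on ring B | O=C[C@](C=C)(CC/C=C(\C)CCC=C(C)C)c1ccc(OC)c(Oc2cc([C@@](CC/C=C(\C)CCC=C(C)C)(C=C)C=O)cc(OCOC)c2OCOC)c1
F3 | step 17 | bis(hydrazone) of F2 | NN=C[C@](C=C)(CC/C=C(\C)CCC=C(C)C)c1ccc(OC)c(Oc2cc([C@@](CC/C=C(\C)CCC=C(C)C)(C=C)C=NN)cc(OCOC)c2OCOC)c1
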